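The target is a single 31-membered lactone ring made of the ester oxygen, the carbonyl carbon C1 and 29 contiguous methylenes C2–C30, with no branch or stereocentre. Because all bonds from C2 to C30 join plain CH2 groups, the open C30 chain is cut at C19–C20. A crossed Kolbe electrolysis forms this bond in one operation from 12-acetoxydodecanoic acid (C20–C30) and monomethyl eicosanedioate (C1–C19), each losing CO2, and delivers the whole chain with its ends already differentiated as acetate and methyl ester. Both acids are one step from commodity chemicals; saponification and high-dilution Yamaguchi closure of the C1–O bond then give the ring.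

Key step: step 3

Remark: the chain is numbered as in the seco acid (C1 = carboxyl carbon, C30 = carbinol carbon); the carboxylate ions and alkyl radicals of the electrolysis are short-lived electrode species and carry no compound numbers.

Step 1
Reactants: 1 12-hydroxydodecanoic acid
Product: 2 12-acetoxydodecanoic acid
Conditions: AcOH (solvent, ca. 0.2 M), TsOH·H2O (cat.), 100 °C; then NaOAc, evaporate, crystallise
Reagents that add atoms: acetic acid, CC(=O)O
Why: Fischer esterification of the primary alcohol in an about hundredfold molar excess of acetic acid, so that mass action should drive O-acetylation to completion and keep self-esterification of 1 negligible, while the carboxyl group stays free.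

Step 2
Reactants: 3 eicosanedioic acid
Product: 4 monomethyl eicosanedioate (20-methoxy-20-oxoicosanoic acid)
Conditions: MeOH (1.2 equiv), H2SO4 (cat.), 1,4-dioxane, 80 °C; filtration of unreacted 3, silica chromatography
Reagents that add atoms: methanol, CO
Why: Fischer esterification with limiting methanol should give a statistical mixture of the two remote, independent carboxyls in which the half-ester is expected to be the largest component, and it is separable from the sparingly soluble diacid and the neutral diester, both of which can be recycled.

Step 3
Reactants: 2 12-acetoxydodecanoic acid; 4 monomethyl eicosanedioate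
Product: 5 methyl 30-acetoxytriacontanoate
Conditions: 2 (4 equiv), 4 (1 equiv), NaOMe (0.05–0.1 equiv per CO2H), MeOH/light petroleum, smooth Pt foil anode, Pt cathode, undivided cell, ca. 0.25 A cm−2, 45–50 °C, to pH ca. 8; then AcOH
Reagents that add atoms: none
Why: At smooth platinum above the critical potential, the two carboxylates (only partly neutralised in weakly acidic methanol) are each oxidised by one electron to acyloxy radicals that lose CO2 at once; the resulting primary 11-acetoxyundecyl and 18-(methoxycarbonyl)octadecyl radicals build up in the layer on the anode and combine to form the C19–C20 bond. The closest known reaction type is the crossed (mixed) Kolbe electrolysis of a dicarboxylic half-ester with an ω-acyloxy alkanoic acid. No ring is closed and no stereocentre is created, so there is no closure mode and no controlling element to specify. Two selectivities are needed: radical coupling over further oxidation to the cation (Hofer–Moest pathway), secured by both radicals being unbranched, primary and free of any α-heteroatom, and cross- over homo-coupling, which is only statistical and is therefore biased by the fourfold excess of 2 so that most radicals derived from 4 should meet an acetoxyundecyl partner. The remote acetate and methyl ester are not oxidised at the Kolbe potential and should not be solvolysed if the electrolysis is stopped near neutrality, while the hydrocarbon co-solvent is meant to keep the long-chain products off the anode. The C22 diacetate and C38 diester homodimers differ from 5 by eight carbons each and should be removable by fractional crystallisation and chromatography.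

Step 4
Reactants: 5 methyl 30-acetoxytriacontanoate
Product: 7 30-hydroxytriacontanoic acid, via potassium 30-hydroxytriacontanoate 6 (not isolated)
Conditions: KOH (6 equiv), EtOH/THF/H2O, reflux; then 2 M HCl, filtration
Reagents that add atoms: potassium hydroxide, [K+].[OH-]
Why: Saponification should cleave the acetate and the methyl ester in one operation, made irreversible by carboxylate formation, and acidification precipitates the hydroxy acid, the chain carrying nothing else that could react.

Step 5
Reactants: 7 30-hydroxytriacontanoic acid
Product: 9 triacontan-30-olide (oxacyclohentriacontan-2-one), via 30-hydroxytriacontanoic 2,4,6-trichlorobenzoic anhydride 8 (not isolated)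
Conditions: 2,4,6-Cl3C6H2COCl, Et3N, THF/toluene, 40 °C; then syringe-pump addition to DMAP, toluene, reflux (final ca. 1 mM)
Reagents that add atoms: none
Why: Yamaguchi macrolactonisation, in which the carboxylate forms the mixed anhydride, DMAP transfers the aliphatic acyl group (the aryl carbonyl is shielded by its two ortho chlorines) and the C30 hydroxyl closes the strain-free 31-membered ring under high dilution, where ring closure should outrun oligomerisation.

Compound list
1 | 12-hydroxydodecanoic acid | OCCCCCCCCCCCC(=O)O | starting material
2 | 12-acetoxydodecanoic acid | CC(=O)OCCCCCCCCCCCC(=O)O | intermediate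
3 | eicosanedioic acid (icosanedioic acid) | OC(=O)CCCCCCCCCCCCCCCCCCC(=O)O | starting material
4 | monomethyl eicosanedioate (20-methoxy-20-oxoicosanoic acid) | COC(=O)CCCCCCCCCCCCCCCCCCC(=O)O | intermediate
5 | methyl 30-acetoxytriacontanoate | CC(=O)OCCCCCCCCCCCCCCCCCCCCCCCCCCCCCC(=O)OC | intermediate
6 | potassium 30-hydroxytriacontanoate | [K+].[O-]C(=O)CCCCCCCCCCCCCCCCCCCCCCCCCCCCCO | intermediate (not isolated)
7 | 30-hydroxytriacontanoic acid | OCCCCCCCCCCCCCCCCCCCCCCCCCCCCCC(=O)O | intermediate
8 | 30-hydroxytriacontanoic 2,4,6-trichlorobenzoic anhydride | OCCCCCCCCCCCCCCCCCCCCCCCCCCCCCC(=O)OC(=O)c1c(Cl)cc(Cl)cc1Cl | intermediate (not isolated)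
9 | triacontan-30-olide (oxacyclohentriacontan-2-one; achiral, no stereocentres) | O=C1CCCCCCCCCCCCCCCCCCCCCCCCCCCCCO1 | target

Total step count: 5. Longest linear sequence: 4 steps (1 → 2 → 5 → 7 → 9, or equally 3 → 4 → 5 → 7 → 9).

Steps most likely to fail

Step 3 (crossed Kolbe electrolysis). Radical pairing is statistical and the sparingly soluble long-chain products may film the anode. Current efficiency would then fall, disproportionation and two-electron (Hofer–Moest) products would grow, and the cross-product might not be freed from the homodimers. The fallback builds the chain by polar, non-statistical bond formation; it sets out from 4 and returns at 7. The free carboxyl of 4 is reduced chemoselectively (BH3·SMe2, THF, 0 °C to rt) to methyl 20-hydroxyicosanoate F1, which is oxidised (TEMPO cat., PhI(OAc)2, CH2Cl2, rt) to methyl 20-oxoicosanoate F2. Separately, 10-bromodecan-1-ol and PPh3 (MeCN, reflux) give (10-hydroxydecyl)triphenylphosphonium bromide F3, which NaN(SiMe3)2 (2.1 equiv, THF, −78 to 0 °C) converts to sodium 10-(triphenylphosphoranylidene)decan-1-olate F4. Wittig olefination of F2 with F4 (−78 °C to rt) should give methyl (Z)-30-hydroxytriacont-20-enoate F5, whose double-bond geometry is irrelevant. Hydrogenation (H2, 10% Pd/C, EtOAc/THF, 40 °C) gives methyl 30-hydroxytriacontanoate F6, and saponification under the conditions of step 4 leads through 6 to 7.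

Step 5 (macrolactonisation). Intermolecular acylation may compete with closure of the very large ring, and limited solubility of the seco acid may prevent true high dilution of the activated monomer, so that linear oligoesters and the diolide form. The fallback closes the ring at the other end of the ester linkage, by O-alkylation instead of acyl activation; it sets out from 7 and returns at 9. The alcohol of 7 is converted (HBr, 33% in AcOH, H2SO4 cat., 90 °C) to 30-bromotriacontanoic acid F7. This is added slowly to Cs2CO3 in DMF at 80 °C (final ca. 1 mM), where caesium 30-bromotriacontanoate F8 should cyclise by intramolecular SN2 displacement at C30 to give 9.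

Step 2 (mono-esterification). The esterification cannot distinguish the two carboxyls, and the waxy diacid, half-ester and diester may co-crystallise or streak on silica, so that pure 4 is obtained only with heavy recycling. The fallback replaces statistical esterification by desymmetrisation through precipitation; it sets out from 3 and returns at 4. Exhaustive Fischer esterification (MeOH, H2SO4 cat., reflux) gives dimethyl eicosanedioate F9. Half-saponification with Ba(OH)2·8H2O (0.5 equiv, MeOH/THF, rt) should precipitate barium bis(20-methoxy-20-oxoicosanoate) F10 as soon as one ester group is cleaved, which protects the second. Filtration, washing out residual diester and acidification (2 M HCl) give 4.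

Further compounds
F1 | step 3 | methyl 20-hydroxyicosanoate | COC(=O)CCCCCCCCCCCCCCCCCCCO
F2 | step 3 | methyl 20-oxoicosanoate | COC(=O)CCCCCCCCCCCCCCCCCCC=O
F3 | step 3 | (10-hydroxydecyl)triphenylphosphonium bromide | OCCCCCCCCCC[P+](c1ccccc1)(c1ccccc1)c1ccccc1.[Br-]
F4 | step 3 | sodium 10-(triphenylphosphoranylidene)decan-1-olate | [Na+].[O-]CCCCCCCCCC=P(c1ccccc1)(c1ccccc1)c1ccccc1
F5 | step 3 | methyl (Z)-30-hydroxytriacont-20-enoate | COC(=O)CCCCCCCCCCCCCCCCCC/C=C\CCCCCCCCCO
F6 | step 3 | methyl 30-hydroxytriacontanoate | COC(=O)CCCCCCCCCCCCCCCCCCCCCCCCCCCCCO
F7 | step 5 | 30-bromotriacontanoic acid | OC(=O)CCCCCCCCCCCCCCCCCCCCCCCCCCCCCBr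
F8 | step 5 | caesium 30-bromotriacontanoate | [Cs+].[O-]C(=O)CCCCCCCCCCCCCCCCCCCCCCCCCCCCCBr
F9 | step 2 | dimethyl eicosanedioate | COC(=O)CCCCCCCCCCCCCCCCCCC(=O)OC
F10 | step 2 | barium bis(20-methoxy-20-oxoicosanoate) | [Ba+2].[O-]C(=O)CCCCCCCCCCCCCCCCCCC(=O)OC.[O-]C(=O)CCCCCCCCCCCCCCCCCCC(=O)OC
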